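**Retrosynthetic overview**
1. Ring B is formed last. Its methyl peroxyketal comes from a dioxinol that closes when a γ-hydroperoxy E-enone is photoisomerised to Z; the ketal carbon is equilibrated against the neighbouring C–OO centre and the unwanted C6 epimer is recycled.
2. The enone comes from a Horner–Wadsworth–Emmons reaction of a ring-A β-ketophosphonate with an α-peroxy aldehyde. Its C–OO centre is the carbinol of dimethyl (S)-malate, inverted by SN2 with a protected hydroperoxide.
3. The ketophosphonate comes from a ring-A aldehyde. That aldehyde is made by a new cis-selective C–C bond formation on the cyclic peroxycarbenium ion of a ring-A peroxy-lactol, then C=C transfer hydrogenation and one-carbon homologation.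
4. The peroxy-lactol (ring A, formed first) comes from photoisomerisation–cyclisation of a γ-hydroperoxy E-enal. Its C–OO centre is D-norvaline (diazotisation with retention, then SN2 inversion).
5. Ring order: ring A (steps 7 and 8), then ring B (step 14).

Assumption: ring A is the 3-propyl-6-alkyl-3,6-dihydro-1,2-dioxine and ring B the 6-methoxy peroxyketal ring; locants follow the names below.

**Route**

Step 1
Reactants: 1 2,3-dimethylbut-2-ene
Product: 2 2-methoxypropan-2-yl hydroperoxide
Conditions: O3, MeOH/CH2Cl2, −78 °C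
Reagents that add atoms: ozone, [O-][O+]=O; methanol, CO
Why: Criegee ozonolysis in which the acetone oxide is trapped by methanol to give the α-methoxy hydroperoxide (no stereocentre).

Step 2
Reactants: 3 D-norvaline
Product: 4 (R)-2-hydroxypentanoic acid
Conditions: NaNO2, 1 M H2SO4, 0 to 20 °C
Reagents that add atoms: water, O
Why: Diazotisation of the α-amino acid goes with retention through the α-lactone (double inversion), so the bought (R) centre is carried over.

Step 3
Reactants: 4 (R)-2-hydroxypentanoic acid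
Product: 5 methyl (R)-2-hydroxypentanoate
Conditions: MeOH, H2SO4 (cat.), reflux
Reagents that add atoms: methanol, CO
Why: Fischer esterification that does not touch the stereocentre.

Step 4
Reactants: 5 methyl (R)-2-hydroxypentanoate; 2 2-methoxypropan-2-yl hydroperoxide
Product: 7 methyl (S)-2-[(2-methoxypropan-2-yl)peroxy]pentanoate, via triflate 6 (not isolated)
Conditions: Tf2O, 2,6-lutidine, CH2Cl2, −78 °C; then 2/KOt-Bu, THF, −78 to 0 °C
Reagents that add atoms: none
Why: SN2 displacement of the α-triflyloxy ester by the peroxide anion of 2 goes with inversion, turning the bought (R)-carbinol into the (S)-C–OO centre (propyl-bearing carbon of ring A).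

Step 5
Reactants: 7 methyl (S)-2-[(2-methoxypropan-2-yl)peroxy]pentanoate
Product: 8 (S)-2-[(2-methoxypropan-2-yl)peroxy]pentanal
Conditions: i-Bu2AlH (1.1 equiv), CH2Cl2, −78 °C; aq. KNaC4H4O6
Reagents that add atoms: none
Why: Low-temperature i-Bu2AlH half-reduction of the α-oxygenated ester stops at the tetrahedral O–Al(i-Bu)2 hemiacetal, and the dialkyl peroxyketal survives at −78 °C.

Step 6
Reactants: 8 (S)-2-[(2-methoxypropan-2-yl)peroxy]pentanal; 9 (triphenylphosphoranylidene)acetaldehyde
Product: 10 (S,E)-4-[(2-methoxypropan-2-yl)peroxy]hept-2-enal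
Conditions: toluene, 40 °C
Reagents that add atoms: none
Why: Wittig olefination with the stabilised, non-basic formyl ylide is E-selective and leaves the α-peroxy stereocentre intact.

Step 7
Reactants: 10 (S,E)-4-[(2-methoxypropan-2-yl)peroxy]hept-2-enal
Product: 13 (6S)-6-propyl-3,6-dihydro-1,2-dioxin-3-ol (both anomers), via E-hydroperoxy enal 11 (not isolated), via Z-hydroperoxy enal 12 (not isolated)
Conditions: AcOH/THF/H2O (4:2:1), 20 °C; then hv (350 nm), MeCN, 0 °C
Reagents that add atoms: none
Why: Acid hydrolysis frees the hydroperoxide and E-to-Z photoisomerisation of the enal lets OOH add to CHO, so the Z isomer is drained as the six-membered peroxy-hemiacetal faster than it can absorb again (photochemical isomerisation–cyclisation; the C–OO centre is untouched).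

Step 8
Reactants: 13 (6S)-6-propyl-3,6-dihydro-1,2-dioxin-3-ol; 14 1-(trimethylsilyloxy)buta-1,3-diene
Product: 15 (E)-4-[(3R,6S)-6-propyl-3,6-dihydro-1,2-dioxin-3-yl]but-2-enal
Conditions: 14 (2 equiv), Me3SiOTf (0.2 equiv), CH2Cl2, −78 °C
Reagents that add atoms: none
Why: Proposed new method: Me3SiOTf ionises the peroxy-lactol to a cyclic allylic peroxycarbenium ion (2H-1,2-dioxin-2-ium), the silyloxydiene attacks through its terminal carbon at the carbon next to oxygen, and pseudo-axial attack on the half-chair with propyl pseudo-equatorial gives the 3,6-cis ring, so the new centre is set by the bought one; the closest known reactions are Lewis-acid additions of silyl nucleophiles to saturated peroxycarbenium ions from monoperoxy acetals and vinylogous Mukaiyama or Ferrier-type C-glycosylations of oxocarbenium ions.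

Step 9
Reactants: 15 (E)-4-[(3R,6S)-6-propyl-3,6-dihydro-1,2-dioxin-3-yl]but-2-enal
Product: 16 4-[(3R,6S)-6-propyl-3,6-dihydro-1,2-dioxin-3-yl]butanal
Conditions: diethyl 2,6-dimethyl-1,4-dihydropyridine-3,5-dicarboxylate (1.2 equiv), Bn2NH·CF3CO2H (10 mol%), THF, 20 °C
Reagents that add atoms: none
Why: Iminium-catalysed transfer hydrogenation with the Hantzsch ester reduces only the enal C=C, leaving the ring alkene and the O–O bond alone.

Step 10
Reactants: 16 4-[(3R,6S)-6-propyl-3,6-dihydro-1,2-dioxin-3-yl]butanal; 17 dimethyl (diazomethyl)phosphonate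
Product: 18 dimethyl {2-oxo-5-[(3R,6S)-6-propyl-3,6-dihydro-1,2-dioxin-3-yl]pentyl}phosphonate
Conditions: Sc(OTf)3 (10 mol%), CH2Cl2, 0 to 20 °C
Reagents that add atoms: none
Why: Roskamp-type homologation (Lewis-acid addition of the diazo compound, loss of N2, 1,2-hydride shift) gives the β-ketophosphonate; Sc(OTf)3 replaces the usual SnCl2, which would reduce the O–O bond.

Step 11
Reactants: 19 dimethyl (S)-malate; 2 2-methoxypropan-2-yl hydroperoxide
Product: 21 dimethyl (R)-2-[(2-methoxypropan-2-yl)peroxy]butanedioate, via triflate 20 (not isolated)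
Conditions: Tf2O, 2,6-lutidine, CH2Cl2, −78 °C; then 2/KOt-Bu, THF, −78 to 0 °C
Reagents that add atoms: none
Why: SN2 displacement of the α-triflate by the weakly basic peroxide anion goes with inversion and outruns elimination to fumarate, turning the bought (S)-carbinol into the (R)-C–OO centre (C3 of ring B).

Step 12
Reactants: 21 dimethyl (R)-2-[(2-methoxypropan-2-yl)peroxy]butanedioate
Product: 22 methyl (R)-3-[(2-methoxypropan-2-yl)peroxy]-4-oxobutanoate
Conditions: i-Bu2AlH (1.05 equiv), toluene/CH2Cl2, −78 °C; aq. KNaC4H4O6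
Reagents that add atoms: none
Why: Regioselective i-Bu2AlH half-reduction, because the ester flanked by the peroxy oxygen is the more electrophilic and gives the stable tetrahedral hemiacetal; the stereocentre is untouched.

Step 13
Reactants: 18 dimethyl {2-oxo-5-[(3R,6S)-6-propyl-3,6-dihydro-1,2-dioxin-3-yl]pentyl}phosphonate; 22 methyl (R)-3-[(2-methoxypropan-2-yl)peroxy]-4-oxobutanoate
Product: 23 methyl (3R,4E)-3-[(2-methoxypropan-2-yl)peroxy]-6-oxo-9-[(3R,6S)-6-propyl-3,6-dihydro-1,2-dioxin-3-yl]non-4-enoate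
Conditions: LiCl, i-Pr2NEt, MeCN, 0 °C
Reagents that add atoms: none
Why: Horner–Wadsworth–Emmons olefination under Masamune–Roush conditions gives the E-enone with a base mild enough for the dioxine ring and the α-peroxy aldehyde.

Step 14
Reactants: 23 methyl (3R,4E)-3-[(2-methoxypropan-2-yl)peroxy]-6-oxo-9-[(3R,6S)-6-propyl-3,6-dihydro-1,2-dioxin-3-yl]non-4-enoate
Product: 28 methyl 2-[(3R,6S)-6-methoxy-6-{3-[(3R,6S)-6-propyl-3,6-dihydro-1,2-dioxin-3-yl]propyl}-3,6-dihydro-1,2-dioxin-3-yl]acetate, via hydroperoxy E-enone 24 (not isolated), via hydroperoxy Z-enone 25 (not isolated), via dioxinol 26 (not isolated), via C6-epimeric ketal 27 (not isolated)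
Conditions: TsOH·H2O (5 mol%), MeOH, 20 °C; then hv (350 nm), 0 to 20 °C; SiO2 chromatography, the 27-rich fraction returned to TsOH·H2O/MeOH (2 recycles)
Reagents that add atoms: methanol, CO
Why: Transketalisation frees the hydroperoxide, E-to-Z photoisomerisation lets OOH add to the ketone so ring B closes in the photochemical step, and acid-catalysed ketalisation through the peroxycarbenium ion gives both ketal epimers, which interconvert through that ion (about 1.5:1 in favour of 27, which can hold OMe pseudo-axial with both carbon substituents pseudo-equatorial), so 28 is taken off on silica and the crude 27-rich remainder is re-equilibrated in the same acidic methanol until it is converted to 28.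

**Compound list**
1 | 2,3-dimethylbut-2-ene | CC(C)=C(C)C | starting material
2 | 2-methoxypropan-2-yl hydroperoxide | COC(C)(C)OO | intermediate
3 | D-norvaline, (R)-2-aminopentanoic acid | CCC[C@@H](N)C(=O)O | starting material
4 | (R)-2-hydroxypentanoic acid | CCC[C@@H](O)C(=O)O | intermediate
5 | methyl (R)-2-hydroxypentanoate | CCC[C@@H](O)C(=O)OC | intermediate
6 | methyl (R)-2-(trifluoromethylsulfonyloxy)pentanoate | CCC[C@@H](OS(=O)(=O)C(F)(F)F)C(=O)OC | intermediate
7 | methyl (S)-2-[(2-methoxypropan-2-yl)peroxy]pentanoate | CCC[C@H](OOC(C)(C)OC)C(=O)OC | intermediate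
8 | (S)-2-[(2-methoxypropan-2-yl)peroxy]pentanal | CCC[C@H](OOC(C)(C)OC)C=O | intermediate
9 | (triphenylphosphoranylidene)acetaldehyde | O=CC=P(c1ccccc1)(c1ccccc1)c1ccccc1 | starting material
10 | (S,E)-4-[(2-methoxypropan-2-yl)peroxy]hept-2-enal | CCC[C@H](OOC(C)(C)OC)/C=C/C=O | intermediate
11 | (S,E)-4-hydroperoxyhept-2-enal | CCC[C@H](OO)/C=C/C=O | intermediate
12 | (S,Z)-4-hydroperoxyhept-2-enal | CCC[C@H](OO)/C=C\C=O | intermediate
13 | (6S)-6-propyl-3,6-dihydro-1,2-dioxin-3-ol (both anomers) | CCC[C@H]1C=CC(O)OO1 | intermediate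
14 | 1-(trimethylsilyloxy)buta-1,3-diene | C=CC=CO[Si](C)(C)C | starting material
15 | (E)-4-[(3R,6S)-6-propyl-3,6-dihydro-1,2-dioxin-3-yl]but-2-enal | CCC[C@H]1C=C[C@@H](C/C=C/C=O)OO1 | intermediate
16 | 4-[(3R,6S)-6-propyl-3,6-dihydro-1,2-dioxin-3-yl]butanal | CCC[C@H]1C=C[C@@H](CCCC=O)OO1 | intermediate
17 | dimethyl (diazomethyl)phosphonate | [N-]=[N+]=CP(=O)(OC)OC | starting material
18 | dimethyl {2-oxo-5-[(3R,6S)-6-propyl-3,6-dihydro-1,2-dioxin-3-yl]pentyl}phosphonate | CCC[C@H]1C=C[C@@H](CCCC(=O)CP(=O)(OC)OC)OO1 | intermediate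
19 | dimethyl (S)-malate | COC(=O)C[C@H](O)C(=O)OC | starting material
20 | dimethyl (S)-2-(trifluoromethylsulfonyloxy)butanedioate | COC(=O)C[C@H](OS(=O)(=O)C(F)(F)F)C(=O)OC | intermediate
21 | dimethyl (R)-2-[(2-methoxypropan-2-yl)peroxy]butanedioate | COC(=O)C[C@@H](OOC(C)(C)OC)C(=O)OC | intermediate
22 | methyl (R)-3-[(2-methoxypropan-2-yl)peroxy]-4-oxobutanoate | COC(=O)C[C@@H](OOC(C)(C)OC)C=O | intermediate
23 | methyl (3R,4E)-3-[(2-methoxypropan-2-yl)peroxy]-6-oxo-9-[(3R,6S)-6-propyl-3,6-dihydro-1,2-dioxin-3-yl]non-4-enoate | CCC[C@H]1C=C[C@@H](CCCC(=O)/C=C/[C@@H](CC(=O)OC)OOC(C)(C)OC)OO1 | intermediate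
24 | methyl (3R,4E)-3-hydroperoxy-6-oxo-9-[(3R,6S)-6-propyl-3,6-dihydro-1,2-dioxin-3-yl]non-4-enoate | CCC[C@H]1C=C[C@@H](CCCC(=O)/C=C/[C@@H](CC(=O)OC)OO)OO1 | intermediate
25 | methyl (3R,4Z)-3-hydroperoxy-6-oxo-9-[(3R,6S)-6-propyl-3,6-dihydro-1,2-dioxin-3-yl]non-4-enoate | CCC[C@H]1C=C[C@@H](CCCC(=O)/C=C\[C@@H](CC(=O)OC)OO)OO1 | intermediate
26 | methyl 2-[(3R)-6-hydroxy-6-{3-[(3R,6S)-6-propyl-3,6-dihydro-1,2-dioxin-3-yl]propyl}-3,6-dihydro-1,2-dioxin-3-yl]acetate (both C6 epimers) | CCC[C@H]1C=C[C@@H](CCCC2(O)C=C[C@@H](CC(=O)OC)OO2)OO1 | intermediate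
27 | methyl 2-[(3R,6R)-6-methoxy-6-{3-[(3R,6S)-6-propyl-3,6-dihydro-1,2-dioxin-3-yl]propyl}-3,6-dihydro-1,2-dioxin-3-yl]acetate (C6 epimer of 28) | CCC[C@H]1C=C[C@@H](CCC[C@]2(OC)C=C[C@@H](CC(=O)OC)OO2)OO1 | intermediate
28 | methyl 2-[(3R,6S)-6-methoxy-6-{3-[(3R,6S)-6-propyl-3,6-dihydro-1,2-dioxin-3-yl]propyl}-3,6-dihydro-1,2-dioxin-3-yl]acetate | CCC[C@H]1C=C[C@@H](CCC[C@@]2(OC)C=C[C@@H](CC(=O)OC)OO2)OO1 | target

**Totals and weak points**

Total step count: 14. Longest linear sequence: 11 steps (steps 2 to 10, then 13 and 14).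

The three steps most likely to fail are steps 7, 8 and 10; step 8, the proposed new C–C bond formation, is the likeliest of the three.

Step 7 (photoisomerisation–cyclisation). Photoenolisation of the Z-enal through γ-hydrogen abstraction would erase the C–OO centre, and the hydroperoxide may not tolerate long irradiation. The fallback sets out from 8 and comes back at 13. Wittig reaction of 8 with the ylide from (1,3-dioxolan-2-ylmethyl)triphenylphosphonium bromide (LiN(SiMe3)2, THF, −78 °C) gives the Z-alkenyl dioxolane 2-[(1Z,3S)-3-[(2-methoxypropan-2-yl)peroxy]hex-1-en-1-yl]-1,3-dioxolane F1. Aqueous AcOH then cleaves both acetals, and the Z-hydroperoxy enal 12 closes to 13 in the dark.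

Step 8 (proposed new method). It may give a poor cis:trans ratio, attack at the vinylogous ring carbon, or Lewis-acid fragmentation of the peroxide. The fallback uses known chemistry, sets out from 9 and comes back at 16.
- Compound 9 and butanal give (E)-hex-2-enal F2.
- Wittig reaction with the ylide from [4-(1,3-dioxolan-2-yl)butyl]triphenylphosphonium bromide (NaN(SiMe3)2, THF) gives 2-[(4Z,6E)-deca-4,6-dien-1-yl]-1,3-dioxolane F3.
- I2-catalysed isomerisation gives 2-[(4E,6E)-deca-4,6-dien-1-yl]-1,3-dioxolane F4.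
- Singlet-oxygen [4+2] cycloaddition (O2, tetraphenylporphyrin, hv) gives the racemic cis-endoperoxide acetal 2-{3-[(3R,6S)-6-propyl-3,6-dihydro-1,2-dioxin-3-yl]propyl}-1,3-dioxolane F5, and aqueous acid gives 16 as the racemate.

The cis relation is then secure, but ring A is no longer set by the bought centre. The two diastereomers of 28 obtained after steps 10, 13 and 14 therefore have to be separated by preparative HPLC.

Step 10 (Roskamp-type homologation). The standard SnCl2 promoter cannot be used next to an O–O bond, and Sc(OTf)3 with the diazophosphonate is less tested. The fallback sets out from 16 and comes back at 18. Pinnick oxidation (NaClO2, NaH2PO4, 2-methylbut-2-ene, t-BuOH/H2O) gives 4-[(3R,6S)-6-propyl-3,6-dihydro-1,2-dioxin-3-yl]butanoic acid F6. Carbonyldiimidazole in THF gives the acyl imidazole 1-{4-[(3R,6S)-6-propyl-3,6-dihydro-1,2-dioxin-3-yl]butanoyl}imidazole F7, which is C-acylated by Mg[O2CCH2P(O)(OMe)2]2 with loss of CO2 to give 18.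

Further compounds
F1 | step 7 | 2-[(1Z,3S)-3-[(2-methoxypropan-2-yl)peroxy]hex-1-en-1-yl]-1,3-dioxolane | CCC[C@H](OOC(C)(C)OC)/C=C\C1OCCO1
F2 | step 8 | (E)-hex-2-enal | CCC/C=C/C=O
F3 | step 8 | 2-[(4Z,6E)-deca-4,6-dien-1-yl]-1,3-dioxolane | CCC/C=C/C=C\CCCC1OCCO1
F4 | step 8 | 2-[(4E,6E)-deca-4,6-dien-1-yl]-1,3-dioxolane | CCC/C=C/C=C/CCCC1OCCO1
F5 | step 8 | rac-2-{3-[(3R,6S)-6-propyl-3,6-dihydro-1,2-dioxin-3-yl]propyl}-1,3-dioxolane (racemic cis, one enantiomer drawn) | CCC[C@H]1C=C[C@@H](CCCC2OCCO2)OO1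
F6 | step 10 | 4-[(3R,6S)-6-propyl-3,6-dihydro-1,2-dioxin-3-yl]butanoic acid | CCC[C@H]1C=C[C@@H](CCCC(=O)O)OO1
F7 | step 10 | 1-{4-[(3R,6S)-6-propyl-3,6-dihydro-1,2-dioxin-3-yl]butanoyl}imidazole | CCC[C@H]1C=C[C@@H](CCCC(=O)n2ccnc2)OO1
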